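Germacranolide locants are used: C6 is the lactone CH–O, C7 the ring-fusion CH, C8 the isovalerate carbon, C3 the acetate carbon, C1/C10 the epoxide, C11 the α-carbon, C12 the lactone carbonyl, C13 the exocyclic CH2. Everything rests on opening the ten-membered carbocycle at C6–C7 and deleting C12. In the key step an acyclic Z-enal (C6) ending in a terminal allene (C7=C11=C13) takes up CO2 on zerovalent nickel: C11–C12 forms, and the resulting 2-carboxyallylnickel adds through C7 to the C6 aldehyde, closing the carbocycle; lactonisation gives the cis-fused α-methylene-γ-butyrolactone. The step exploits the lactone ring O–C12–C11–C7–C6 fused at C6–C7. The precursor is a 12-nor-farnesane chain built from 4-methylanisole.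

Key step: step 12

Assumption: the antipodes of the chiral controllers in steps 3 and 6 are those whose accepted transition-state models give Re-face addition at C8 and Si-face addition at C3; if either model proved reversed for these aldehydes, the mirror-image controller would be used.

Step 1
Reactants: 1 4-methylanisole
Product: 2 1-methoxy-4-methylcyclohexa-1,4-diene
Conditions: Li, NH3 (l), t-BuOH, THF, −78 to −33 °C
Reagents that add atoms: none
Why: Birch reduction of an anisole leaves the enol ether and the methyl-bearing olefin unconjugated in a 1,4-diene, so the future C1=C10 olefin is held in a ring and can only be cis.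

Step 2
Reactants: 2 1-methoxy-4-methylcyclohexa-1,4-diene
Product: 4 methyl (3Z)-4-methyl-6-oxohex-3-enoate, via methoxy hydroperoxide 3 (not isolated)
Conditions: O3 (1.0 equiv), CH2Cl2/MeOH, −78 °C; Me2S, −78 to 0 °C; used crude
Reagents that add atoms: ozone [O-][O+]=O
Why: Chemoselective ozonolysis cleaves the electron-rich enol ether bond much faster than the trisubstituted olefin, giving an ester end (future C3) and an aldehyde end (future C8) on a Z-olefin inherited from the ring.

Step 3
Reactants: 4 methyl (3Z)-4-methyl-6-oxohex-3-enoate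
Product: 5 methyl (3Z,6S)-6-hydroxy-4-methylnona-3,7,8-trienoate
Conditions: (R,R)-2-bromo-4,5-diphenyl-1,3-bis(p-tolylsulfonyl)-1,3,2-diazaborolidine, allenyltributylstannane, CH2Cl2, 0 °C to rt; then 4, −78 °C
Reagents that add atoms: allenyltributylstannane C=C=C[Sn](CCCC)(CCCC)CCCC
Why: Enantioselective propargylboration: the stannane transmetalates (SE2′) to a B-propargyl diazaborolidine that adds to the aldehyde through a six-membered chair (SE2′ again) to give the allenyl carbinol, the (R,R)-controller directing Re-face attack to set (S)-C8, while the ester is inert at −78 °C.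

Step 4
Reactants: 5 methyl (3Z,6S)-6-hydroxy-4-methylnona-3,7,8-trienoate
Product: 6 methyl (3Z,6S)-6-[(tert-butyldimethylsilyl)oxy]-4-methylnona-3,7,8-trienoate
Conditions: TBSCl, imidazole, DMF, 0 °C to rt
Reagents that add atoms: tert-butyldimethylsilyl chloride CC(C)(C)[Si](C)(C)Cl
Why: Standard silylation of the secondary alcohol gives an ether that should outlast the hydride, organometallic and oxidative steps and is removed last.

Step 5
Reactants: 6 methyl (3Z,6S)-6-[(tert-butyldimethylsilyl)oxy]-4-methylnona-3,7,8-trienoate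
Product: 7 (3Z,6S)-6-[(tert-butyldimethylsilyl)oxy]-4-methylnona-3,7,8-trienal
Conditions: iBu2AlH (1.05 equiv), CH2Cl2, −78 °C; MeOH, then aq. potassium sodium tartrate; used crude
Reagents that add atoms: none
Why: Partial ester reduction: the aluminium hemiacetal is stable at −78 °C and releases the aldehyde only on work-up, so the skipped olefin is never exposed to base.

Step 6
Reactants: 7 (3Z,6S)-6-[(tert-butyldimethylsilyl)oxy]-4-methylnona-3,7,8-trienal
Product: 8 methyl (4R,6Z,9S)-9-[(tert-butyldimethylsilyl)oxy]-4-hydroxy-7-methyldodeca-6,10,11-trien-2-ynoate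
Conditions: methyl propiolate, Me2Zn, (S,S)-ProPhenol (20 mol %), Ph3PO (40 mol %), toluene, 0 °C
Reagents that add atoms: methyl propiolate C#CC(=O)OC
Why: Zinc–ProPhenol asymmetric alkynylation: the dinuclear zinc catalyst binds the aldehyde and the zinc acetylide together, and the (S,S)-ligand is taken to deliver the alkyne to the Si face, setting (R)-C3 without strong base.

Step 7
Reactants: 8 methyl (4R,6Z,9S)-9-[(tert-butyldimethylsilyl)oxy]-4-hydroxy-7-methyldodeca-6,10,11-trien-2-ynoate
Product: 9 methyl (4R,6Z,9S)-9-[(tert-butyldimethylsilyl)oxy]-7-methyl-4-[(triethylsilyl)oxy]dodeca-6,10,11-trien-2-ynoate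
Conditions: Et3SiOTf, 2,6-lutidine, CH2Cl2, −78 °C
Reagents that add atoms: triethylsilyl trifluoromethanesulfonate CC[Si](CC)(CC)OS(=O)(=O)C(F)(F)F
Why: Silylation with the triflate and a hindered pyridine avoids conjugate addition of a nucleophilic base to the ynoate, and the TES ether prevents butenolide formation in step 8 and can later be cleaved beside TBS.

Step 8
Reactants: 9 methyl (4R,6Z,9S)-9-[(tert-butyldimethylsilyl)oxy]-7-methyl-4-[(triethylsilyl)oxy]dodeca-6,10,11-trien-2-ynoate
Product: 10 methyl (2Z,4R,6Z,9S)-9-[(tert-butyldimethylsilyl)oxy]-3,7-dimethyl-4-[(triethylsilyl)oxy]dodeca-2,6,10,11-tetraenoate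
Conditions: Me2CuLi (from CuI and MeLi), THF, −78 °C; aq. NH4Cl at −78 °C
Reagents that add atoms: lithium dimethylcuprate [Li+].C[Cu-]C
Why: Conjugate addition (syn-carbocupration) to the ynoate and cold protonation of the vinylcopper with retention place the new C15 methyl and H5 cis, which is the Z-enoate with C3 and C6 cis.

Step 9
Reactants: 10 methyl (2Z,4R,6Z,9S)-9-[(tert-butyldimethylsilyl)oxy]-3,7-dimethyl-4-[(triethylsilyl)oxy]dodeca-2,6,10,11-tetraenoate
Product: 11 methyl (2Z,4R)-5-{(2R,3S)-3-[(2S)-2-[(tert-butyldimethylsilyl)oxy]penta-3,4-dien-1-yl]-3-methyloxiran-2-yl}-3-methyl-4-[(triethylsilyl)oxy]pent-2-enoate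
Conditions: D-fructose-derived ketone catalyst (0.3 equiv), KHSO5 (as 2KHSO5·KHSO4·K2SO4), K2CO3, Bu4NHSO4, MeCN/dimethoxymethane/aq. Na2B4O7 buffer, 0 °C
Reagents that add atoms: potassium peroxymonosulfate [K+].[O-]S(=O)(=O)OO
Why: Shi epoxidation: the chiral dioxirane attacks the electron-rich C1=C10 olefin through the spiro transition state set by the trans C2–C1=C10–CH3 frame, which should give the (1R,10S) cis-epoxide, while the enoate and the allene (deactivated by its allylic silyloxy group) react far more slowly.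

Step 10
Reactants: 11 methyl (2Z,4R)-5-{(2R,3S)-3-[(2S)-2-[(tert-butyldimethylsilyl)oxy]penta-3,4-dien-1-yl]-3-methyloxiran-2-yl}-3-methyl-4-[(triethylsilyl)oxy]pent-2-enoate
Product: 12 (2Z,4R)-5-{(2R,3S)-3-[(2S)-2-[(tert-butyldimethylsilyl)oxy]penta-3,4-dien-1-yl]-3-methyloxiran-2-yl}-3-methyl-4-[(triethylsilyl)oxy]pent-2-en-1-ol
Conditions: iBu2AlH (2.5 equiv), CH2Cl2, −78 °C; aq. potassium sodium tartrate
Reagents that add atoms: none
Why: 1,2-Reduction of the enoate at −78 °C gives the Z-allylic alcohol without opening the trisubstituted epoxide or touching the silyl ethers.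

Step 11
Reactants: 12 (2Z,4R)-5-{(2R,3S)-3-[(2S)-2-[(tert-butyldimethylsilyl)oxy]penta-3,4-dien-1-yl]-3-methyloxiran-2-yl}-3-methyl-4-[(triethylsilyl)oxy]pent-2-en-1-ol
Product: 13 (2Z,4R)-5-{(2R,3S)-3-[(2S)-2-[(tert-butyldimethylsilyl)oxy]penta-3,4-dien-1-yl]-3-methyloxiran-2-yl}-3-methyl-4-[(triethylsilyl)oxy]pent-2-enal
Conditions: TEMPO (10 mol %), PhI(OAc)2, CH2Cl2, pH 7 buffer, 0 °C to rt; used at once
Reagents that add atoms: none
Why: Oxoammonium (TEMPO) oxidation of the primary allylic alcohol is near-neutral, stops at the aldehyde and preserves the Z geometry of neral-type enals.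

Step 12
Reactants: 13 (2Z,4R)-5-{(2R,3S)-3-[(2S)-2-[(tert-butyldimethylsilyl)oxy]penta-3,4-dien-1-yl]-3-methyloxiran-2-yl}-3-methyl-4-[(triethylsilyl)oxy]pent-2-enal
Product: 16 3-O-triethylsilyl-8-O-tert-butyldimethylsilyl macrolactone (ring configuration as in 20), via oxanickelacycle 14 (not isolated), via hydroxy acid 15 (not isolated)
Conditions: Ni(cod)2 (1.5 equiv), DBU (3 equiv), CO2 (1 atm), THF (3 mM), 0 °C to rt; aq. NH4Cl; then EDC·HCl, DMAP (cat.), CH2Cl2, 0 °C
Reagents that add atoms: carbon dioxide O=C=O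
Why: Proposed new method: zerovalent nickel ligated by DBU couples CO2 oxidatively with the terminal C11=C13 π-bond of the allene from the face anti to C8, bonding the CO2 carbon to the central carbon C11 and giving oxanickelacycle 14, a Z-configured σ-allylnickel carboxylate whose γ-carbon C7 then adds to the tethered C6 aldehyde through a six-membered chair; protonation gives hydroxy acid 15, which the carbodiimide closes to the lactone. The closest known reaction type is the nickel-promoted carboxylation/cyclization cascade of allenyl aldehydes under CO2 that forms five- and six-membered carbocycles, together with the three-component coupling of terminal allenes, CO2 and aldehydes; only the ten-membered ring size is new, and that closure mirrors the Barbier-type allylmetal–aldehyde macrocyclizations used for germacranolides. The ten-membered carbocycle closes by intramolecular carbonyl allylation (10-exo-trig at the C=O, SE2′ at the allyl unit) and the lactone by 5-exo-trig acyl substitution. C7 is controlled by C8: with H8 eclipsing the allyl unit (minimum allylic 1,3-strain) the aldehyde, delivered by the C9 tether, attacks anti to the silyloxy group; C6 is controlled by the chair with the Z-allylnickel (C8 axial, C5 equatorial), which gives the syn adduct and hence the cis-fused lactone. The step needs CO2 capture to outrun allene oligomerization and direct allene–aldehyde coupling (excess CO2 at 0 °C), ring closure to outrun intermolecular allylation (high dilution, and the Z-olefin and cis-epoxide pre-fold the chain), and retention of the Z-enal (low temperature, DBU buffered as its CO2 adduct).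

Step 13
Reactants: 16 3-O-triethylsilyl-8-O-tert-butyldimethylsilyl macrolactone
Product: 17 3-hydroxy-8-O-tert-butyldimethylsilyl macrolactone
Conditions: HF·pyridine, pyridine, THF, 0 °C
Reagents that add atoms: none
Why: Buffered fluoride cleaves the more labile, less hindered allylic TES ether faster than the secondary TBS ether, and the pyridine buffer protects the epoxide.

Step 14
Reactants: 17 3-hydroxy-8-O-tert-butyldimethylsilyl macrolactone
Product: 18 3-acetoxy-8-O-tert-butyldimethylsilyl macrolactone
Conditions: Ac2O, pyridine, DMAP (cat.), CH2Cl2, 0 °C to rt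
Reagents that add atoms: acetic anhydride CC(=O)OC(C)=O
Why: DMAP-catalysed acylation of the free C3 alcohol touches no stereocentre.

Step 15
Reactants: 18 3-acetoxy-8-O-tert-butyldimethylsilyl macrolactone
Product: 19 3-acetoxy-8-hydroxy macrolactone
Conditions: HF·pyridine, THF, 0 °C to rt
Reagents that add atoms: none
Why: Fluoride desilylation under mildly acidic conditions should leave the acetate, the epoxide and the base-sensitive α-methylene lactone intact.

Step 16
Reactants: 19 3-acetoxy-8-hydroxy macrolactone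
Product: 20 CNP0157657.2
Conditions: 3-methylbutanoic anhydride, DMAP, pyridine, CH2Cl2, 0 °C to rt
Reagents that add atoms: 3-methylbutanoic anhydride CC(C)CC(=O)OC(=O)CC(C)C
Why: DMAP-catalysed acylation of the hindered C8 alcohol gives the isovalerate and is run at once so that the free 8-hydroxy lactone has no time to translactonise.

Compound list

1 | 4-methylanisole | COc1ccc(C)cc1 | starting material
2 | 1-methoxy-4-methylcyclohexa-1,4-diene | COC1=CCC(C)=CC1 | intermediate
3 | methyl (3Z)-6-hydroperoxy-6-methoxy-4-methylhex-3-enoate (not isolated) | COC(=O)C/C=C(/C)CC(OC)OO | intermediate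
4 | methyl (3Z)-4-methyl-6-oxohex-3-enoate | COC(=O)C/C=C(/C)CC=O | intermediate
5 | methyl (3Z,6S)-6-hydroxy-4-methylnona-3,7,8-trienoate | COC(=O)C/C=C(/C)C[C@H](O)C=C=C | intermediate
6 | methyl (3Z,6S)-6-[(tert-butyldimethylsilyl)oxy]-4-methylnona-3,7,8-trienoate | COC(=O)C/C=C(/C)C[C@H](O[Si](C)(C)C(C)(C)C)C=C=C | intermediate
7 | (3Z,6S)-6-[(tert-butyldimethylsilyl)oxy]-4-methylnona-3,7,8-trienal | O=CC/C=C(/C)C[C@H](O[Si](C)(C)C(C)(C)C)C=C=C | intermediate
8 | methyl (4R,6Z,9S)-9-[(tert-butyldimethylsilyl)oxy]-4-hydroxy-7-methyldodeca-6,10,11-trien-2-ynoate | COC(=O)C#C[C@H](O)C/C=C(/C)C[C@H](O[Si](C)(C)C(C)(C)C)C=C=C | intermediate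
9 | methyl (4R,6Z,9S)-9-[(tert-butyldimethylsilyl)oxy]-7-methyl-4-[(triethylsilyl)oxy]dodeca-6,10,11-trien-2-ynoate | COC(=O)C#C[C@H](O[Si](CC)(CC)CC)C/C=C(/C)C[C@H](O[Si](C)(C)C(C)(C)C)C=C=C | intermediate
10 | methyl (2Z,4R,6Z,9S)-9-[(tert-butyldimethylsilyl)oxy]-3,7-dimethyl-4-[(triethylsilyl)oxy]dodeca-2,6,10,11-tetraenoate | COC(=O)/C=C(/C)[C@H](O[Si](CC)(CC)CC)C/C=C(/C)C[C@H](O[Si](C)(C)C(C)(C)C)C=C=C | intermediate
11 | methyl (2Z,4R)-5-{(2R,3S)-3-[(2S)-2-[(tert-butyldimethylsilyl)oxy]penta-3,4-dien-1-yl]-3-methyloxiran-2-yl}-3-methyl-4-[(triethylsilyl)oxy]pent-2-enoate | COC(=O)/C=C(/C)[C@H](O[Si](CC)(CC)CC)C[C@H]1O[C@@]1(C)C[C@H](O[Si](C)(C)C(C)(C)C)C=C=C | intermediate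
12 | the corresponding (2Z)-pent-2-en-1-ol (C6 alcohol; other centres as in 11) | OC/C=C(/C)[C@H](O[Si](CC)(CC)CC)C[C@H]1O[C@@]1(C)C[C@H](O[Si](C)(C)C(C)(C)C)C=C=C | intermediate
13 | the corresponding (2Z)-pent-2-enal (C6 aldehyde, terminal allene C7=C11=C13; other centres as in 11) | O=C/C=C(/C)[C@H](O[Si](CC)(CC)CC)C[C@H]1O[C@@]1(C)C[C@H](O[Si](C)(C)C(C)(C)C)C=C=C | intermediate
14 | oxanickelacycle (not isolated): 4-alkylidene-1-oxa-2-nickelacyclopentan-5-one from the allene terminus of 13 and CO2, C8 cis to CH2–Ni, two DBU on nickel | O=C/C=C(/C)[C@H](O[Si](CC)(CC)CC)C[C@H]1O[C@@]1(C)C[C@H](O[Si](C)(C)C(C)(C)C)/C=C1\C[Ni]OC1=O.C1CCN2CCCN=C2CC1.C1CCN2CCCN=C2CC1 | intermediate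
15 | hydroxy acid (not isolated): 2-(ten-membered ring-7-yl)prop-2-enoic acid with free 6-OH, H6/H7 cis, other centres as in 20 | OC(=O)C(=C)[C@H]1[C@@H](O)/C=C(/C)[C@H](O[Si](CC)(CC)CC)C[C@H]2O[C@@]2(C)C[C@@H]1O[Si](C)(C)C(C)(C)C | intermediate
16 | 3-O-triethylsilyl-8-O-tert-butyldimethylsilyl-1,10-epoxygermacra-4Z,11(13)-dien-12,6-olide (configuration as in 20) | C=C1C(=O)O[C@H]2/C=C(/C)[C@H](O[Si](CC)(CC)CC)C[C@H]3O[C@@]3(C)C[C@H](O[Si](C)(C)C(C)(C)C)[C@@H]12 | intermediate
17 | 3-hydroxy-8-O-tert-butyldimethylsilyl lactone (configuration as in 20) | C=C1C(=O)O[C@H]2/C=C(/C)[C@H](O)C[C@H]3O[C@@]3(C)C[C@H](O[Si](C)(C)C(C)(C)C)[C@@H]12 | intermediate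
18 | 3-acetoxy-8-O-tert-butyldimethylsilyl lactone (configuration as in 20) | C=C1C(=O)O[C@H]2/C=C(/C)[C@H](OC(C)=O)C[C@H]3O[C@@]3(C)C[C@H](O[Si](C)(C)C(C)(C)C)[C@@H]12 | intermediate
19 | 3-acetoxy-8-hydroxy lactone (configuration as in 20) | C=C1C(=O)O[C@H]2/C=C(/C)[C@H](OC(C)=O)C[C@H]3O[C@@]3(C)C[C@H](O)[C@@H]12 | intermediate
20 | CNP0157657.2, (1R,3R,6S,7R,8S,10S)-3-acetoxy-1,10-epoxy-8-(3-methylbutanoyloxy)germacra-4Z,11(13)-dien-12,6-olide, lactone cis-fused | C=C1C(=O)O[C@H]2/C=C(/C)[C@H](OC(C)=O)C[C@H]3O[C@@]3(C)C[C@H](OC(=O)CC(C)C)[C@@H]12 | target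

Total steps: 16. Longest linear sequence: 16 steps (from 1).

Steps most likely to fail

Step 12. The allylnickel carboxylate may add too slowly across the ten-membered distance, so that protonolysis on work-up (carboxylation without ring closure), intermolecular allylation or allene oligomerization take over; DBU may also isomerise the Z-enal.

Step 6. The skipped C1=C10 olefin may migrate into conjugation, or the enolisable aldehyde may self-condense, under the zinc alkoxide before alkynylation, and facial control may be incomplete. The fallback sets out from 7. Lithium methyl propiolate (LiN(SiMe3)2, THF, −90 °C) adds fast without stereocontrol to give 8 mixed with its C3 epimer F1. The mixture is oxidised (Dess–Martin periodinane, NaHCO3) to the ynone F2, and Midland reduction with (R)-Alpine-Borane (B-isopinocampheyl-9-borabicyclo[3.3.1]nonane from (+)-α-pinene) returns the (R)-carbinol, rejoining the route at 8.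

Step 9. The allene may be oxidised competitively, or facial selectivity may erode because the larger substituent on C10 is cis to C2. The fallback sets out from 8, whose free C3 hydroxyl is homoallylic to C1=C10. Hydroxyl-directed vanadium-catalysed epoxidation (VO(OiPr)3, chiral bishydroxamic acid ligand, cumene hydroperoxide, toluene, 0 °C) delivers oxygen only to the olefin within reach of the vanadium alkoxide, with the ligand setting the face, and gives epoxy alcohol F3. Silylation (Et3SiOTf, 2,6-lutidine) gives the silyl ether F4, and Me2CuLi at −78 °C, where the ynoate reacts faster than the trisubstituted epoxide, rejoins the route at 11.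

Further compounds

F1 | step 6 | methyl (4S,6Z,9S)-9-[(tert-butyldimethylsilyl)oxy]-4-hydroxy-7-methyldodeca-6,10,11-trien-2-ynoate | COC(=O)C#C[C@@H](O)C/C=C(/C)C[C@H](O[Si](C)(C)C(C)(C)C)C=C=C
F2 | step 6 | methyl (6Z,9S)-9-[(tert-butyldimethylsilyl)oxy]-7-methyl-4-oxododeca-6,10,11-trien-2-ynoate | COC(=O)C#CC(=O)C/C=C(/C)C[C@H](O[Si](C)(C)C(C)(C)C)C=C=C
F3 | step 9 | methyl (4R)-5-{(2R,3S)-3-[(2S)-2-[(tert-butyldimethylsilyl)oxy]penta-3,4-dien-1-yl]-3-methyloxiran-2-yl}-4-hydroxypent-2-ynoate | COC(=O)C#C[C@H](O)C[C@H]1O[C@@]1(C)C[C@H](O[Si](C)(C)C(C)(C)C)C=C=C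
F4 | step 9 | methyl (4R)-5-{(2R,3S)-3-[(2S)-2-[(tert-butyldimethylsilyl)oxy]penta-3,4-dien-1-yl]-3-methyloxiran-2-yl}-4-[(triethylsilyl)oxy]pent-2-ynoate | COC(=O)C#C[C@H](O[Si](CC)(CC)CC)C[C@H]1O[C@@]1(C)C[C@H](O[Si](C)(C)C(C)(C)C)C=C=C
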